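**Retrosynthetic overview**
1. The quinone comes from a 4-methoxy-1-naphthol, with C1=O re-formed by oxidative hydrolysis. Its C3–C1′ bond is traced back to the O4–C1′ bond of an aryl hexaprenyl ether by an O→C allyl relay.
2. Key disconnection: the O4–C1′ aryl allyl ether bond, made by site-selective O-alkylation of 2,8-dimethylnaphthalene-1,4-diol. The C1–OH is shielded by the 2-methyl and the peri 8-methyl. The ether protects the chain head during chain growth and is the latent C–C bond.
3. The C30 chain is split into C15 + C15 at C12′–C13′: an ω-bromofarnesyl ether plus farnesylbarium. One building block, (E,E)-farnesyl chloride, is used twice.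
4. Both quinone C–O bonds and the 2,8-dimethyl pattern come from a double C–H oxygenation of 1,7-dimethylnaphthalene.
5. Ring order: no ring is built. Both carbocycles come intact from 1,7-dimethylnaphthalene.

Assumption: the target has no stereocentre, so "single enantiomer" is read as the single all-E (2′E,6′E,10′E,14′E,18′E) geometric isomer.

**Step 1**
Reactants: 1 1,7-dimethylnaphthalene
Product: 2 2,8-dimethyl-1,4-naphthoquinone
Conditions: H5IO6 (4 equiv), CrO3 (10 mol %), MeCN, 5 °C, 2 h
Reagents that add atoms: periodic acid, OI(=O)(O)(O)(O)O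
Why: Cr(VI)-catalysed arene-to-p-quinone oxidation, in which only the ring carrying the β-methyl has both α-positions (C5 and C8) free, so the 1,4-quinone can form only there, which fixes the 2,8-dimethyl pattern and installs both C–O bonds at once (no stereocentre).

**Step 2**
Reactants: 3 (2E,6E)-farnesol
Product: 4 (2E,6E)-farnesyl chloride
Conditions: NCS (1.1 equiv), Me2S (1.2 equiv), CH2Cl2, −40 → 0 °C
Reagents that add atoms: N-chlorosuccinimide, O=C1CCC(=O)N1Cl
Why: Corey–Kim-type chlorination, in which chloride displaces the alkoxysulfonium group by SN2 at the primary carbon under neutral conditions, so there is no allylic transposition and both E alkenes are kept.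

**Step 3**
Reactants: 2 2,8-dimethyl-1,4-naphthoquinone; 4 (2E,6E)-farnesyl chloride
Product: 7 4-[(2E,6E)-farnesyloxy]-1-methoxy-2,8-dimethylnaphthalene, via 2,8-dimethylnaphthalene-1,4-diol 5 (not isolated), via O4-farnesyl mono-ether 6 (not isolated)
Conditions: Na2S2O4, EtOAc/H2O, rt, phase cut, swap to degassed DMF; Cs2CO3 (1.0 equiv), 4 (1.0 equiv), Bu4NI (10 mol %), 0 °C → rt; then MeI (3 equiv), Cs2CO3 (1.5 equiv), 40 °C
Reagents that add atoms: iodomethane, CI
Why: Site-selective Williamson etherification, in which the C1–OH of 5 is walled in by the 2-methyl and the peri 8-methyl, so the more acidic and open C4–O⁻ attacks the primary allylic carbon by SN2 (E kept, O over C favoured by Cs⁺/DMF), and the air-sensitive mono-ether 6 is capped at O1 by MeI in the same flask.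

**Step 4**
Reactants: 7 4-[(2E,6E)-farnesyloxy]-1-methoxy-2,8-dimethylnaphthalene
Product: 8 (2E,6E,10E)-12-[(4-methoxy-3,5-dimethylnaphthalen-1-yl)oxy]-2,6,10-trimethyldodeca-2,6,10-trien-1-ol
Conditions: SeO2 (10 mol %), t-BuOOH (2 equiv), salicylic acid (10 mol %), CH2Cl2, 0 °C → rt, stopped at about 70% conversion
Reagents that add atoms: tert-butyl hydroperoxide, CC(C)(C)OO
Why: Sharpless SeO2/t-BuOOH allylic hydroxylation (ene reaction, then [2,3]-shift) attacks the most electron-rich and least hindered terminal isopropylidene at its E-methyl, which sets the only new alkene geometry (the later 10′E), while the alkene next to the aryloxy group is deactivated.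

**Step 5**
Reactants: 8 (2E,6E,10E)-12-[(4-methoxy-3,5-dimethylnaphthalen-1-yl)oxy]-2,6,10-trimethyldodeca-2,6,10-trien-1-ol
Product: 9 4-{[(2E,6E,10E)-12-bromo-3,7,11-trimethyldodeca-2,6,10-trien-1-yl]oxy}-1-methoxy-2,8-dimethylnaphthalene
Conditions: CBr4 (1.2 equiv), PPh3 (1.25 equiv), CH2Cl2, −20 → 0 °C
Reagents that add atoms: carbon tetrabromide, BrC(Br)(Br)Br
Why: Appel bromination is a neutral SN2 at the primary allylic carbon, so the E geometry and the acid-labile aryl allyl ether both survive.

**Step 6**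
Reactants: 4 (2E,6E)-farnesyl chloride; 9 4-{[(2E,6E,10E)-12-bromo-3,7,11-trimethyldodeca-2,6,10-trien-1-yl]oxy}-1-methoxy-2,8-dimethylnaphthalene
Product: 11 4-[(all-E)-hexaprenyloxy]-1-methoxy-2,8-dimethylnaphthalene, via farnesylbarium chloride 10 (not isolated)
Conditions: Li, biphenyl, BaI2, THF, rt; 4 (1.5 equiv), −78 °C; then 9, −78 °C
Reagents that add atoms: none
Why: Allylbarium allyl–allyl cross-coupling, in which allylbarium reagents made at −78 °C keep their E geometry and attack allylic bromides α,α′ (SN2), giving the head-to-tail 1,5-diene without transposition while the aryl ethers stay inert.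

**Step 7**
Reactants: 11 4-[(all-E)-hexaprenyloxy]-1-methoxy-2,8-dimethylnaphthalene
Product: 15 2,8-dimethyl-3-[(all-E)-hexaprenyl]-1,4-naphthoquinone (8-methylmenaquinone-6), via bromomagnesium naphthoxide 12 (not isolated), via hexaprenyl bromide 13 (not isolated), via C3-hexaprenyl naphthol 14 (not isolated)
Conditions: MgBr2·OEt2 (30 mol %), 2,6-di-tert-butylpyridine (30 mol %), toluene, 0 → 25 °C, Ar, dark; then DDQ (1.05 equiv), THF/H2O, 0 °C
Reagents that add atoms: water, O
Why: Proposed new method: a MgBr2-catalysed halide-relay O→C allyl transfer, in which Mg²⁺ binds the ether oxygen and bromide opens the O–CH2 bond by SN2 to give the pair 12 + 13; these recombine in non-polar toluene within the magnesium aryloxide aggregate by SN2 attack of the only free ortho carbon (C3) on the primary carbon of 13, and MgBr2 is released when the dienone tautomerises to 14; O-realkylation only regenerates 11 and is undone again, whereas C-alkylation is irreversible, so the system funnels to 14; no free allyl cation or strong Brønsted acid is present (the hindered pyridine buffers traces of HBr), which is why the 2′E geometry, the linear connectivity and the five remote alkenes should survive and chroman closure should be avoided; the closest known reaction types are the clay-, Florisil- or Bi(OTf)3-promoted [1,3] shift of aryl prenyl ethers and the ortho-C-allylation of magnesium or lithium aryloxides by allylic bromides in non-polar solvents; the closing DDQ/H2O operation is the known oxidative hydrolysis of a 4-methoxy-1-naphthol (water adds at C1, methanol leaves), DDQ does not oxidise the bromide present, and no stereocentre is created.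

**Compound list**
1 | 1,7-dimethylnaphthalene | Cc1ccc2cccc(C)c2c1 | starting material
2 | 2,8-dimethyl-1,4-naphthoquinone | CC1=CC(=O)c2cccc(C)c2C1=O | intermediate
3 | (2E,6E)-farnesol | CC(C)=CCC/C(C)=C/CC/C(C)=C/CO | starting material
4 | (2E,6E)-farnesyl chloride | CC(C)=CCC/C(C)=C/CC/C(C)=C/CCl | intermediate
5 | 2,8-dimethylnaphthalene-1,4-diol | Cc1cc(O)c2cccc(C)c2c1O | intermediate (not isolated)
6 | 4-[(2E,6E)-farnesyloxy]-2,8-dimethylnaphthalen-1-ol | Cc1cc(OC/C=C(C)/CC/C=C(C)/CCC=C(C)C)c2cccc(C)c2c1O | intermediate (not isolated)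
7 | 4-[(2E,6E)-farnesyloxy]-1-methoxy-2,8-dimethylnaphthalene | COc1c(C)cc(OC/C=C(C)/CC/C=C(C)/CCC=C(C)C)c2cccc(C)c12 | intermediate
8 | (2E,6E,10E)-12-[(4-methoxy-3,5-dimethylnaphthalen-1-yl)oxy]-2,6,10-trimethyldodeca-2,6,10-trien-1-ol | COc1c(C)cc(OC/C=C(C)/CC/C=C(C)/CC/C=C(C)/CO)c2cccc(C)c12 | intermediate
9 | 4-{[(2E,6E,10E)-12-bromo-3,7,11-trimethyldodeca-2,6,10-trien-1-yl]oxy}-1-methoxy-2,8-dimethylnaphthalene | COc1c(C)cc(OC/C=C(C)/CC/C=C(C)/CC/C=C(C)/CBr)c2cccc(C)c12 | intermediate
10 | (2E,6E)-farnesylbarium chloride | CC(C)=CCC/C(C)=C/CC/C(C)=C/C[Ba]Cl | intermediate (not isolated)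
11 | 4-[(2E,6E,10E,14E,18E)-3,7,11,15,19,23-hexamethyltetracosa-2,6,10,14,18,22-hexaen-1-yloxy]-1-methoxy-2,8-dimethylnaphthalene | COc1c(C)cc(OC/C=C(C)/CC/C=C(C)/CC/C=C(C)/CC/C=C(C)/CC/C=C(C)/CCC=C(C)C)c2cccc(C)c12 | intermediate
12 | bromomagnesium 4-methoxy-3,5-dimethylnaphthalen-1-olate | COc1c(C)cc(O[Mg]Br)c2cccc(C)c12 | intermediate (not isolated)
13 | (all-E)-hexaprenyl bromide | CC(C)=CCC/C(C)=C/CC/C(C)=C/CC/C(C)=C/CC/C(C)=C/CC/C(C)=C/CBr | intermediate (not isolated)
14 | 2-[(all-E)-hexaprenyl]-4-methoxy-3,5-dimethylnaphthalen-1-ol | COc1c(C)c(C/C=C(C)/CC/C=C(C)/CC/C=C(C)/CC/C=C(C)/CC/C=C(C)/CCC=C(C)C)c(O)c2cccc(C)c12 | intermediate (not isolated)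
15 | 2,8-dimethyl-3-[(all-E)-hexaprenyl]-1,4-naphthoquinone (CID101244058) | CC(C)=CCC/C(C)=C/CC/C(C)=C/CC/C(C)=C/CC/C(C)=C/CC/C(C)=C/CC1=C(C)C(=O)c2c(C)cccc2C1=O | target

**Totals**
Total step count: 7.
Longest linear sequence: 6 steps (1 → 2 → 7 → 8 → 9 → 11 → 15). The arm 3 → 4 → 7 → … → 15 is equally long.

**Three steps most likely to fail**

*Step 7 (the new method).*
- Risks: MgBr2 may be too weak to open the ether. Crossover may leave des-allyl naphthol and O,C-bis-allylated material. The transient allylic bromide 13 may leak E → Z, or react SN2′ to give the reverse-prenyl isomer.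
- Fallback (known chemistry): it sets out from 11 and comes back at 15. The 4-alkoxy-1-methoxynaphthalene is cleaved like a p-methoxyphenyl ether with CAN in MeCN/H2O at 0 °C. This releases all-E-hexaprenol F1 and returns quinone 2. Quinone 2 is reduced to 5 with Na2S2O4 as in step 3. Then 5 is condensed with F1 under BF3·OEt2 in dioxane, the classical Friedel–Crafts allylation of a menadiol-type hydroquinone with a polyprenol, with C3 the only free site. This gives 3-[(all-E)-hexaprenyl]-2,8-dimethylnaphthalene-1,4-diol F2, which Ag2O in Et2O oxidises to 15. The minor 2′Z isomer is removed on AgNO3-impregnated silica.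

*Step 6 (allylbarium coupling).*
- Risks: the quality of the activated barium, Wurtz homocoupling of 4, and some γ-attack.
- Fallback: it sets out from 4 and 9 and comes back at 11, using sulfone-anion alkylation instead of an allylmetal. Compound 4 and sodium p-toluenesulfinate in DMF at rt give (2E,6E)-farnesyl p-tolyl sulfone F3. Deprotonation (n-BuLi, THF/DMPU, −78 °C) and alkylation with 9 give the racemic 13′-(p-tolylsulfonyl) derivative of 11 F4. Buffered sodium amalgam (Na2HPO4, MeOH/THF, −20 °C) removes the sulfonyl group to give 11. Any double-bond-shifted isomer is separated on AgNO3-silica. Pd/LiHBEt3 and Li/EtNH2 are avoided because they would cleave the aryl allyl ether.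

*Step 4 (terminal allylic hydroxylation).*
- Risks: competing oxidation at the internal alkene, over-oxidation to the enal, and a modest yield.
- Fallback: it sets out from 7 and comes back at 8, rebuilding the terminal alkene by olefination instead of C–H oxidation. NBS in THF/H2O at 0 °C gives the terminal racemic 10′-bromo-11′-hydroxy adduct of 7 F5. K2CO3 in MeOH closes it to the racemic 10′,11′-epoxide of 7 F6. H5IO6 in THF/Et2O at 0 °C cleaves this to (4E,8E)-10-[(4-methoxy-3,5-dimethylnaphthalen-1-yl)oxy]-4,8-dimethyldeca-4,8-dienal F7. The stabilised ylide Ph3P=C(CH3)CO2Et in CH2Cl2 gives the E-configured ethyl (2E,6E,10E)-12-[(4-methoxy-3,5-dimethylnaphthalen-1-yl)oxy]-2,6,10-trimethyldodeca-2,6,10-trienoate F8. DIBAL-H at −78 °C reduces F8 to 8.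

**Further compounds**
F1 | step 7 | (2E,6E,10E,14E,18E)-3,7,11,15,19,23-hexamethyltetracosa-2,6,10,14,18,22-hexaen-1-ol (all-E-hexaprenol) | CC(C)=CCC/C(C)=C/CC/C(C)=C/CC/C(C)=C/CC/C(C)=C/CC/C(C)=C/CO
F2 | step 7 | 3-[(all-E)-hexaprenyl]-2,8-dimethylnaphthalene-1,4-diol | Cc1c(O)c2c(C)cccc2c(O)c1C/C=C(C)/CC/C=C(C)/CC/C=C(C)/CC/C=C(C)/CC/C=C(C)/CCC=C(C)C
F3 | step 6 | (2E,6E)-farnesyl p-tolyl sulfone | CC(C)=CCC/C(C)=C/CC/C(C)=C/CS(=O)(=O)c1ccc(C)cc1
F4 | step 6 | racemic 13′-(p-tolylsulfonyl) derivative of 11 | COc1c(C)cc(OC/C=C(C)/CC/C=C(C)/CC/C=C(C)/CC(/C=C(C)/CC/C=C(C)/CCC=C(C)C)S(=O)(=O)c3ccc(C)cc3)c2cccc(C)c12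
F5 | step 4 | racemic 10′-bromo-11′-hydroxy adduct of 7 | COc1c(C)cc(OC/C=C(C)/CC/C=C(C)/CCC(Br)C(C)(C)O)c2cccc(C)c12
F6 | step 4 | racemic 10′,11′-epoxide of 7 | COc1c(C)cc(OC/C=C(C)/CC/C=C(C)/CCC3OC3(C)C)c2cccc(C)c12
F7 | step 4 | (4E,8E)-10-[(4-methoxy-3,5-dimethylnaphthalen-1-yl)oxy]-4,8-dimethyldeca-4,8-dienal | COc1c(C)cc(OC/C=C(C)/CC/C=C(C)/CCC=O)c2cccc(C)c12
F8 | step 4 | ethyl (2E,6E,10E)-12-[(4-methoxy-3,5-dimethylnaphthalen-1-yl)oxy]-2,6,10-trimethyldodeca-2,6,10-trienoate | COc1c(C)cc(OC/C=C(C)/CC/C=C(C)/CC/C=C(C)/C(=O)OCC)c2cccc(C)c12
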